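Retrosynthesis: the C2–C1' bond between the lower pyran ring and the bridging catechol ring is cut first (to a (3S)-chroman-2,3-diol lactol and a 4-arylflavan-3-ol with boron at C1'), then the upper C4–C6' bond (to a flavan-3,4-diol and 3,4-bis(benzyloxy)phenol), then the lactol at O1–C2 and C4–C4a (to an aryl Grignard reagent and methyl (S)-glycidate).
Forward: the lower pyran ring closes as a lactone and is reduced to the lactol; the upper chroman comes intact from (2R,3R)-fustin and is arylated at C4 by a phenol whose OH is then turned into the boron handle; the halves are joined and the six benzyl ethers removed.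
Enabling feature: lower C2 is an acetal-type carbon (bonded to ring oxygen O1) flanked by the C3 hydroxyl, so without its aryl group it is a lactol carbon whose O1=C2 oxocarbenium ion can take the aryl group from a boron atom held on the C3 oxygen; C1' is para to a ring oxygen (a good ipso migrating carbon), and the upper 3-OH holds the boron in a six-membered ring.
Stereochemistry: upper C2 and C3 come from fustin, upper C4 from attack anti to the 3-OH (3,4-trans), lower C3 from methyl (S)-glycidate, and lower C2 from boron-tethered cis delivery that converges both lactol anomers on (2S,3S).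

Key step: step 10

Assumption: (2R,3R)-fustin, 5-(benzyloxy)-2-bromophenol, 3,4-bis(benzyloxy)phenol and methyl (S)-glycidate are taken as purchasable, and any C4 epimer of diol 11 is carried along because C4 is ionised in step 7.

Step 1
Reactants: 1 5-(benzyloxy)-2-bromophenol
Product: 2 4-(benzyloxy)-1-bromo-2-(methoxymethoxy)benzene
Conditions: MOMCl, i-Pr2NEt, CH2Cl2, 0 °C → rt
Reagents that add atoms: chloromethyl methyl ether (MOMCl), COCCl
Why: Williamson-type O-alkylation of the only phenol gives a methoxymethyl acetal that survives the Grignard step and is removed later by acid.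

Step 2
Reactants: 2 4-(benzyloxy)-1-bromo-2-(methoxymethoxy)benzene; 3 methyl (2S)-oxirane-2-carboxylate (methyl (S)-glycidate)
Product: 5 methyl (2S)-3-[4-(benzyloxy)-2-(methoxymethoxy)phenyl]-2-hydroxypropanoate, via aryl Grignard reagent 4 (not isolated)
Conditions: Mg, THF, 40 °C; then 3, CuI (10 mol %), THF, −40 → −20 °C; aq. NH4Cl
Reagents that add atoms: none
Why: Copper-catalysed (monovalent copper) ring opening of a terminal epoxide by an aryl Grignard reagent should occur by SN2 attack at the CH2 carbon faster than ester addition at low temperature, so the stereocentre of 3 is untouched and becomes lower C3 (S).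

Step 3
Reactants: 5 methyl (2S)-3-[4-(benzyloxy)-2-(methoxymethoxy)phenyl]-2-hydroxypropanoate
Product: 7 (3S)-7-(benzyloxy)-3-hydroxychroman-2-one, via free phenol ester 6 (not isolated)
Conditions: CF3CO2H, CH2Cl2, 0 °C → rt; then TsOH·H2O (5 mol %), toluene, 80 °C
Reagents that add atoms: none
Why: Acid cleavage of the methoxymethyl acetal frees the ortho phenol, which lactonises onto the methyl ester (intramolecular transesterification, 6-exo-trig) and so closes the lower pyran ring without touching C3.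

Step 4
Reactants: 7 (3S)-7-(benzyloxy)-3-hydroxychroman-2-one
Product: 8 (3S)-7-(benzyloxy)chroman-2,3-diol (lactol as a mixture of C2 anomers)
Conditions: i-Bu2AlH (2.2 equiv), CH2Cl2, −78 °C; aq. potassium sodium tartrate
Reagents that add atoms: none
Why: Partial reduction of a lactone by i-Bu2AlH should stop at the lactol because the aluminium hemiacetal is stable at −78 °C; C3 is untouched and the anomeric mixture at C2 is funnelled in step 10.

Step 5
Reactants: 9 (2R,3R)-fustin, (2R,3R)-2-(3,4-dihydroxyphenyl)-3,7-dihydroxychroman-4-one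
Product: 10 (2R,3R)-7-(benzyloxy)-2-[3,4-bis(benzyloxy)phenyl]-3-hydroxychroman-4-one
Conditions: BnBr (3.3 equiv), K2CO3, DMF, 0 °C → rt, argon
Reagents that add atoms: benzyl bromide, BrCc1ccccc1
Why: Williamson benzylation under carbonate should alkylate the three phenols and leave the much less acidic secondary 3-hydroxyl free; both stereocentres come from the natural product.

Step 6
Reactants: 10 (2R,3R)-7-(benzyloxy)-2-[3,4-bis(benzyloxy)phenyl]-3-hydroxychroman-4-one
Product: 11 (2R,3S,4R)-7-(benzyloxy)-2-[3,4-bis(benzyloxy)phenyl]chroman-3,4-diol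
Conditions: NaBH4, THF/EtOH, 0 °C
Reagents that add atoms: none
Why: Borohydride reduction of the aryl ketone by axial hydride delivery should give mainly the all-equatorial 2,3-trans-3,4-trans diol, and the C4 configuration is of no consequence because C4 is ionised in step 7.

Step 7
Reactants: 11 (2R,3S,4R)-7-(benzyloxy)-2-[3,4-bis(benzyloxy)phenyl]chroman-3,4-diol; 12 3,4-bis(benzyloxy)phenol
Product: 13 (2R,3S,4R)-7-(benzyloxy)-4-[4,5-bis(benzyloxy)-2-hydroxyphenyl]-2-[3,4-bis(benzyloxy)phenyl]chroman-3-ol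
Conditions: 12 (4 equiv), BF3·OEt2 (0.2 equiv), CH2Cl2, −30 → 0 °C
Reagents that add atoms: none
Why: Friedel–Crafts alkylation (SN1): the 4-hydroxyl ionises to a benzylic cation stabilised by the para 7-benzyloxy group and O1, and the excess phenol attacks through its carbon ortho to OH and para to the 3-benzyloxy group on the face anti to the 3-hydroxyl, which sets C4 as 3,4-trans.

Step 8
Reactants: 13 (2R,3S,4R)-7-(benzyloxy)-4-[4,5-bis(benzyloxy)-2-hydroxyphenyl]-2-[3,4-bis(benzyloxy)phenyl]chroman-3-ol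
Product: 14 4,5-bis(benzyloxy)-2-{(2R,3S,4S)-7-(benzyloxy)-2-[3,4-bis(benzyloxy)phenyl]-3-hydroxychroman-4-yl}phenyl trifluoromethanesulfonate (same spatial arrangement as 13; the C4 descriptor changes by priority only)
Conditions: PhNTf2, Et3N, DMAP (cat.), CH2Cl2, rt
Reagents that add atoms: N-phenylbis(trifluoromethanesulfonimide) (PhNTf2), O=S(=O)(N(c1ccccc1)S(=O)(=O)C(F)(F)F)C(F)(F)F
Why: Sulfonylation of the phenol by PhNTf2 under amine base is chemoselective, because this triflating agent does not react with the secondary alcohol.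

Step 9
Reactants: 14 4,5-bis(benzyloxy)-2-{(2R,3S,4S)-7-(benzyloxy)-2-[3,4-bis(benzyloxy)phenyl]-3-hydroxychroman-4-yl}phenyl trifluoromethanesulfonate
Product: 16 cyclic 3-O-boronic hemiester of (2R,3S,4R)-7-(benzyloxy)-2-[3,4-bis(benzyloxy)phenyl]-4-[4,5-bis(benzyloxy)-2-boronophenyl]chroman-3-ol (boron bonded to C1', to one OH and to the flavan 3-oxygen in a six-membered 2,1-benzoxaborinine ring), via arylboronic acid 15 (not isolated)
Conditions: B2(OH)4, Pd(OAc)2 (5 mol %), XPhos (10 mol %), KOAc, EtOH, 80 °C; then toluene azeotrope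
Reagents that add atoms: tetrahydroxydiboron, OB(O)B(O)O
Why: Miyaura borylation (oxidative addition of zerovalent palladium into the aryl triflate, transmetalation with the diboron reagent, reductive elimination) gives the boronic acid, which should close onto the neighbouring 3-hydroxyl as a six-membered hemiester that masks that alcohol and stabilises the C–B bond.

Step 10
Reactants: 8 (3S)-7-(benzyloxy)chroman-2,3-diol; 16 cyclic 3-O-boronic hemiester of the 4-(2-boronoaryl)flavan-3-ol
Product: 19 (2R,3S,4R)-7-(benzyloxy)-4-{4,5-bis(benzyloxy)-2-[(2S,3S)-7-(benzyloxy)-3-hydroxychroman-2-yl]phenyl}-2-[3,4-bis(benzyloxy)phenyl]chroman-3-ol, via mixed boronic ester 17 (not isolated), via bridged borate 18 (not isolated)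
Conditions: 8 (1.5 equiv), 4 Å MS, toluene, 50 °C; then BF3·OEt2 (0.3 equiv), CH2Cl2/(CF3)2CHOH, −40 → 0 °C; aq. NaHCO3
Reagents that add atoms: none
Why: Proposed new method: the B–OH of 16 condenses with the 3-hydroxyl of lactol 8 to give 17, the anomeric hydroxyl (free to equilibrate through the open hydroxy aldehyde) is ionised by the Lewis acid and passes to boron, and the resulting O1=C2 oxocarbenium ion, flanked by a tetracoordinate aryl borate on O3, takes the electron-rich aryl group (ipso carbon para to a benzyloxy group) from boron through a five-membered transition state, leaving borate 18, which is hydrolysed on work-up. The closest known reaction types are the Petasis reaction of α-hydroxy aldehydes, the cis-selective hydroxyl-directed addition of aryl boronates to cyclic N-acyliminium ions and boron-mediated 1,2-cis delivery to 1,2-anhydro sugars; none has been shown for aryl transfer to a 3-hydroxychroman-2-yl cation. No ring of the target is closed: the lower pyran ring is already in place and the only rings formed are temporary boron-containing ones (the nine-membered borate 18). The new stereocentre, lower C2 (S), is controlled by the existing C3 (S) centre, because the aryl group can leave boron only on the face that carries O3, so both lactol anomers converge on the 2,3-cis product. The step needs aryl transfer to outrun Friedel–Crafts attack of the cation on C6/C8 of the benzyloxy-substituted ring A units and protodeboronation; intramolecular delivery, low temperature and the six-membered boron chelate to the upper 3-oxygen are meant to secure this.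

Step 11
Reactants: 19 (2R,3S,4R)-7-(benzyloxy)-4-{4,5-bis(benzyloxy)-2-[(2S,3S)-7-(benzyloxy)-3-hydroxychroman-2-yl]phenyl}-2-[3,4-bis(benzyloxy)phenyl]chroman-3-ol
Product: 20 (2R,3S,4R)-4-{4,5-dihydroxy-2-[(2S,3S)-3,7-dihydroxychroman-2-yl]phenyl}-2-(3,4-dihydroxyphenyl)chroman-3,7-diol (target)
Conditions: H2 (1 atm), Pd(OH)2/C, THF/MeOH, rt, then work-up under argon
Reagents that add atoms: none
Why: Hydrogenolysis of the six benzyl ethers over Pd(OH)2/C at ambient pressure should leave the benzylic C2–O1 bonds of both pyran rings and all five stereocentres untouched.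

Compound list
1 | 5-(benzyloxy)-2-bromophenol | Oc1cc(OCc2ccccc2)ccc1Br | starting material
2 | 4-(benzyloxy)-1-bromo-2-(methoxymethoxy)benzene | COCOc1cc(OCc2ccccc2)ccc1Br | intermediate
3 | methyl (2S)-oxirane-2-carboxylate | COC(=O)[C@@H]1CO1 | starting material
4 | [4-(benzyloxy)-2-(methoxymethoxy)phenyl]magnesium bromide (not isolated) | COCOc1cc(OCc2ccccc2)ccc1[Mg]Br | intermediate
5 | methyl (2S)-3-[4-(benzyloxy)-2-(methoxymethoxy)phenyl]-2-hydroxypropanoate | COC(=O)[C@@H](O)Cc1ccc(OCc2ccccc2)cc1OCOC | intermediate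
6 | methyl (2S)-3-[4-(benzyloxy)-2-hydroxyphenyl]-2-hydroxypropanoate (not isolated) | COC(=O)[C@@H](O)Cc1ccc(OCc2ccccc2)cc1O | intermediate
7 | (3S)-7-(benzyloxy)-3-hydroxychroman-2-one | c3ccccc3COc1ccc2c(c1)OC(=O)[C@@H](O)C2 | intermediate
8 | (3S)-7-(benzyloxy)chroman-2,3-diol, mixture of C2 anomers | c3ccccc3COc1ccc2c(c1)OC(O)[C@@H](O)C2 | intermediate
9 | (2R,3R)-fustin | O=C1c2ccc(O)cc2O[C@H](c2ccc(O)c(O)c2)[C@H]1O | starting material
10 | (2R,3R)-7-(benzyloxy)-2-[3,4-bis(benzyloxy)phenyl]-3-hydroxychroman-4-one | O=C1c2ccc(OCc3ccccc3)cc2O[C@H](c2ccc(OCc3ccccc3)c(OCc3ccccc3)c2)[C@H]1O | intermediate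
11 | (2R,3S,4R)-7-(benzyloxy)-2-[3,4-bis(benzyloxy)phenyl]chroman-3,4-diol | O[C@@H]1c2ccc(OCc3ccccc3)cc2O[C@H](c2ccc(OCc3ccccc3)c(OCc3ccccc3)c2)[C@H]1O | intermediate
12 | 3,4-bis(benzyloxy)phenol | Oc1ccc(OCc2ccccc2)c(OCc2ccccc2)c1 | starting material
13 | (2R,3S,4R)-7-(benzyloxy)-4-[4,5-bis(benzyloxy)-2-hydroxyphenyl]-2-[3,4-bis(benzyloxy)phenyl]chroman-3-ol | Oc1cc(OCc4ccccc4)c(OCc4ccccc4)cc1[C@@H]1c3ccc(OCc4ccccc4)cc3O[C@H](c3ccc(OCc4ccccc4)c(OCc4ccccc4)c3)[C@H]1O | intermediate
14 | 4,5-bis(benzyloxy)-2-{(2R,3S,4S)-7-(benzyloxy)-2-[3,4-bis(benzyloxy)phenyl]-3-hydroxychroman-4-yl}phenyl trifluoromethanesulfonate | O=S(=O)(Oc1cc(OCc4ccccc4)c(OCc4ccccc4)cc1[C@@H]1c3ccc(OCc4ccccc4)cc3O[C@H](c3ccc(OCc4ccccc4)c(OCc4ccccc4)c3)[C@H]1O)C(F)(F)F | intermediate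
15 | [4,5-bis(benzyloxy)-2-{(2R,3S,4R)-7-(benzyloxy)-2-[3,4-bis(benzyloxy)phenyl]-3-hydroxychroman-4-yl}phenyl]boronic acid (not isolated) | OB(O)c1cc(OCc4ccccc4)c(OCc4ccccc4)cc1[C@@H]1c3ccc(OCc4ccccc4)cc3O[C@H](c3ccc(OCc4ccccc4)c(OCc4ccccc4)c3)[C@H]1O | intermediate
16 | cyclic 3-O-boronic hemiester of 15 (boron bonded to C1', OH and the flavan 3-oxygen; six-membered 2,1-benzoxaborinine ring; flavan centres 2R,3S,4R) | OB5c1cc(OCc4ccccc4)c(OCc4ccccc4)cc1[C@@H]1c3ccc(OCc4ccccc4)cc3O[C@H](c3ccc(OCc4ccccc4)c(OCc4ccccc4)c3)[C@H]1O5 | intermediate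
17 | mixed boronic ester of 16 with the 3-oxygen of lactol 8 (lower C3 S, lower C2 as anomeric mixture; not isolated) | c4ccccc4COc1ccc2c(c1)OC(O)[C@H](C2)OB5c1cc(OCc4ccccc4)c(OCc4ccccc4)cc1[C@@H]1c3ccc(OCc4ccccc4)cc3O[C@H](c3ccc(OCc4ccccc4)c(OCc4ccccc4)c3)[C@H]1O5 | intermediate
18 | bridged borate of 19 (B–OH boron esterified by the upper and the lower 3-oxygen, nine-membered ring; not isolated) | c4ccccc4COc1ccc2c(c1)O[C@@H](c1cc(OCc4ccccc4)c(OCc4ccccc4)cc1[C@@H]1c3ccc(OCc4ccccc4)cc3O[C@H](c3ccc(OCc4ccccc4)c(OCc4ccccc4)c3)[C@H]1OB5O)[C@@H](O5)C2 | intermediate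
19 | (2R,3S,4R)-7-(benzyloxy)-4-{4,5-bis(benzyloxy)-2-[(2S,3S)-7-(benzyloxy)-3-hydroxychroman-2-yl]phenyl}-2-[3,4-bis(benzyloxy)phenyl]chroman-3-ol | c4ccccc4COc1ccc2c(c1)O[C@@H](c1cc(OCc4ccccc4)c(OCc4ccccc4)cc1[C@@H]1c3ccc(OCc4ccccc4)cc3O[C@H](c3ccc(OCc4ccccc4)c(OCc4ccccc4)c3)[C@H]1O)[C@@H](O)C2 | intermediate
20 | (2R,3S,4R)-4-{4,5-dihydroxy-2-[(2S,3S)-3,7-dihydroxychroman-2-yl]phenyl}-2-(3,4-dihydroxyphenyl)chroman-3,7-diol | Oc1ccc2c(c1)O[C@@H](c1cc(O)c(O)cc1[C@@H]1c3ccc(O)cc3O[C@H](c3ccc(O)c(O)c3)[C@H]1O)[C@@H](O)C2 | target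

Total step count: 11. Longest linear sequence: 7 steps (steps 5 to 11, from 9 to 20).

Steps most likely to fail

Step 10 (Proposed new method). The aryl transfer may be too slow at the hindered ipso carbon. In that case protodeboronation by the acid promoter, capture of the oxocarbenium ion by ring A carbons of a second molecule, or enolisation of the lactol with loss of C3 integrity would take over. The fallback uses known chemistry (aryllithium addition to a lactone followed by silane reduction of the lactol, as in C-aryl glycoside synthesis). It sets out from 16 and 7 and comes back at 19. Bromodeboronation of 16 with CuBr2 (MeOH/H2O, 70 °C) should give the aryl bromide (2R,3S,4S)-7-(benzyloxy)-4-[4,5-bis(benzyloxy)-2-bromophenyl]-2-[3,4-bis(benzyloxy)phenyl]chroman-3-ol F1. Lactone 7 would be silylated (TBSCl, imidazole, DMF) to (3S)-7-(benzyloxy)-3-[(tert-butyldimethylsilyl)oxy]chroman-2-one F2. F1 would be converted into its lithium alkoxide and aryllithium (n-BuLi, then t-BuLi, THF, −78 °C) and added to F2 to give the 2-aryl-2-hydroxy-3-silyloxychroman lactol F3, in equilibrium with its open hydroxy ketone. Et3SiH with BF3·OEt2 (CH2Cl2/MeCN, −40 °C) should reduce the 2-aryl oxocarbenium ion on the face opposite the pseudo-axial 3-silyloxy group to the 2,3-cis 3-O-silyl flavan F4. Bu4NF in THF would then give 19.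

Step 7. The benzylic cation may alkylate ring A of a second flavan molecule (oligomerisation) faster than the phenol, the phenol may react at oxygen or at its hindered ortho carbon, and the 3,4-trans preference may erode. The fallback replaces free-cation Friedel–Crafts chemistry by ortho-directed C-alkylation of a magnesium phenoxide with neighbouring-group control. It sets out from 11 and 12 and comes back at 13. Acetylation of 11 (Ac2O, pyridine, DMAP) would give the 3,4-di-O-acetate of 11 F5. The bromomagnesium phenoxide of 12 (EtMgBr, toluene/CH2Cl2, rt) should displace the benzylic 4-acetate through its ortho carbon within the magnesium chelate, while the 3-acetoxy group bridges C4 as an acetoxonium ion and forces trans entry, to give the 3-O-acetate of 13 F6. K2CO3 in MeOH would then give 13.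

Step 9. Oxidative addition into the hindered, electron-rich triflate may be slow, so that reduction of the C–O bond, hydrolysis of the triflate or protodeboronation at 80 °C competes. The fallback avoids palladium and the triflate by going through carbon–nitrogen, carbon–iodine and carbon–lithium bonds. It sets out from 11 and comes back at 16. Friedel–Crafts alkylation of commercial 3,4-bis(benzyloxy)aniline by 11 ((CF3)2CHOH, cat. CF3SO3H, 40 °C), ortho to the amino group and para to the 3-benzyloxy group, should give (2R,3S,4R)-4-[2-amino-4,5-bis(benzyloxy)phenyl]-7-(benzyloxy)-2-[3,4-bis(benzyloxy)phenyl]chroman-3-ol F7. Sandmeyer-type iodination (NaNO2, aq. H2SO4/MeCN, 0 °C, then KI) should give (2R,3S,4S)-7-(benzyloxy)-4-[4,5-bis(benzyloxy)-2-iodophenyl]-2-[3,4-bis(benzyloxy)phenyl]chroman-3-ol F8. Deprotonation and iodine–lithium exchange (n-BuLi, then t-BuLi, THF, −78 °C), B(Oi-Pr)3 and aqueous HCl would then give 16.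

Further compounds
F1 | step 10 | (2R,3S,4S)-7-(benzyloxy)-4-[4,5-bis(benzyloxy)-2-bromophenyl]-2-[3,4-bis(benzyloxy)phenyl]chroman-3-ol | Brc1cc(OCc4ccccc4)c(OCc4ccccc4)cc1[C@@H]1c3ccc(OCc4ccccc4)cc3O[C@H](c3ccc(OCc4ccccc4)c(OCc4ccccc4)c3)[C@H]1O
F2 | step 10 | (3S)-7-(benzyloxy)-3-[(tert-butyldimethylsilyl)oxy]chroman-2-one | c4ccccc4COc1ccc2c(c1)OC(=O)[C@@H](O[Si](C)(C)C(C)(C)C)C2
F3 | step 10 | (3S)-7-(benzyloxy)-2-{4,5-bis(benzyloxy)-2-[(2R,3S,4R)-7-(benzyloxy)-2-[3,4-bis(benzyloxy)phenyl]-3-hydroxychroman-4-yl]phenyl}-3-[(tert-butyldimethylsilyl)oxy]chroman-2-ol, mixture of C2 anomers | c4ccccc4COc1ccc2c(c1)OC(O)(c1cc(OCc4ccccc4)c(OCc4ccccc4)cc1[C@@H]1c3ccc(OCc4ccccc4)cc3O[C@H](c3ccc(OCc4ccccc4)c(OCc4ccccc4)c3)[C@H]1O)[C@@H](O[Si](C)(C)C(C)(C)C)C2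
F4 | step 10 | (2R,3S,4R)-7-(benzyloxy)-4-{4,5-bis(benzyloxy)-2-[(2S,3S)-7-(benzyloxy)-3-[(tert-butyldimethylsilyl)oxy]chroman-2-yl]phenyl}-2-[3,4-bis(benzyloxy)phenyl]chroman-3-ol | c4ccccc4COc1ccc2c(c1)O[C@@H](c1cc(OCc4ccccc4)c(OCc4ccccc4)cc1[C@@H]1c3ccc(OCc4ccccc4)cc3O[C@H](c3ccc(OCc4ccccc4)c(OCc4ccccc4)c3)[C@H]1O)[C@@H](O[Si](C)(C)C(C)(C)C)C2
F5 | step 7 | 3,4-di-O-acetate of diol 11 (all three centres spatially unchanged) | CC(=O)O[C@@H]1c2ccc(OCc3ccccc3)cc2O[C@H](c2ccc(OCc3ccccc3)c(OCc3ccccc3)c2)[C@H]1OC(C)=O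
F6 | step 7 | 3-O-acetate of 13 (centres as in 13) | Oc1cc(OCc4ccccc4)c(OCc4ccccc4)cc1[C@@H]1c3ccc(OCc4ccccc4)cc3O[C@H](c3ccc(OCc4ccccc4)c(OCc4ccccc4)c3)[C@H]1OC(C)=O
F7 | step 9 | (2R,3S,4R)-4-[2-amino-4,5-bis(benzyloxy)phenyl]-7-(benzyloxy)-2-[3,4-bis(benzyloxy)phenyl]chroman-3-ol | Nc1cc(OCc4ccccc4)c(OCc4ccccc4)cc1[C@@H]1c3ccc(OCc4ccccc4)cc3O[C@H](c3ccc(OCc4ccccc4)c(OCc4ccccc4)c3)[C@H]1O
F8 | step 9 | (2R,3S,4S)-7-(benzyloxy)-4-[4,5-bis(benzyloxy)-2-iodophenyl]-2-[3,4-bis(benzyloxy)phenyl]chroman-3-ol | Ic1cc(OCc4ccccc4)c(OCc4ccccc4)cc1[C@@H]1c3ccc(OCc4ccccc4)cc3O[C@H](c3ccc(OCc4ccccc4)c(OCc4ccccc4)c3)[C@H]1O
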